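At the reading, 30 min after the start, what stands in the flask depends on how long its target has been there. For target made at an even pace this comes to 15.0 min, half of the time. That mean time since the molecules were made is the age of the target, and for a slow change the fraction turned into isomer of the product is a rate constant multiplied by this age. The teal run makes 13 % of target in its first 5.00 min and then slows, so in the closed flask gamma, charged like the teal run, the even-pace figure is a floor. The outlet of a well-mixed tank carries target aged 30 min on average, twice that floor.

common to all: free catalyst 16 mM
- teal: starting material 0.40 M; reagent 0.20 M; run made earlier
- violet: starting material 0.40 M; reagent 0.10 M; run made earlier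
- green: starting material 0.40 M; reagent 0.40 M; run made earlier
- alpha: starting material 0.40 M (fed, over 24.0 min); reagent 0.200 M; a stirred flask in which starting material is dosed at a steady rate over 24.0 min without added volume, worked up at 30 min; time 30 min
- zeta: starting material 0.40 M; reagent 0.200 M; a single well-mixed tank run continuously and read at steady state, 30 min in it on average
- gamma: starting material 0.40 M; reagent 0.200 M; a closed flask charged with all of it at once and left for 30 min; time 30 min
- delta: starting material 0.40 M; reagent 0.200 M (fed, over 24.0 min); all but reagent at the start; reagent goes in evenly over 24.0 min, the run ends at 30 min; time 30 min

| run | time / min | target / % | isomer of the product / % |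
|---|---|---|---|
| teal | 5.00 | 13 | 0 |
| teal | 10.0 | 24 | 3 |
| teal | 15.0 | 31 | 1 |
| teal | 20.0 | 38 | 0 |
| violet | 6.00 | 10 | 2 |
| violet | 12.0 | 18 | 0 |
| violet | 20.0 | 22 | 4 |
| violet | 25.0 | 26 | 0 |
| green | 3.00 | 8 | 0 |
| green | 8.00 | 23 | 1 |
| green | 15.0 | 42 | 1 |
| green | 25.0 | 62 | 2 |

(each reading ± 1.5 percentage points)

- the stated concentrations are those of everything mixed, before any reaction; amounts are the same in each set-up
- reactions considered so far: reagent + catalyst intermediate B -> catalyst intermediate C; catalyst intermediate A <-> catalyst intermediate B; starting material + free catalyst -> catalyst intermediate A; target <-> isomer of the product; catalyst intermediate C -> free catalyst + target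
- the feed brings no volume worth counting
- the earlier runs were made in a closed, stirred flask

* the set-up with the highest share of target in all that became target or isomer of the product, at the outlet or at the end ("none" if the first two lie within 2 percentage points) (alpha / zeta / gamma / delta / none)
* share of target in all that became target or isomer of the product, at the outlet or at the end, alpha
* share of target in all that became target or isomer of the product, at the outlet or at the end, zeta
* share of target in all that became target or isomer of the product, at the outlet or at the end, gamma
* share of target in all that became target or isomer of the product, at the outlet or at the end, delta

Two chemists read these tables differently. The first holds that isomer of the product forms side by side with target at a fixed selectivity factor, so that age does not enter. Pooling all the readings, this chemist gets a share of 95.8 % for each set-up, and points out that the teal run reads 3 % of isomer at 10.0 min but 0 % at 20.0 min. The second holds that isomer comes from target, and answers that each of these readings carries a scatter of 1.5 percentage points.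

The forecast is the second chemist's: “Selectivity depends only on product residence time.” It gives 95 % for alpha, 92 % for zeta, 94.7 % for gamma and 95.3 % for delta, with best none. Its tank loses 1.51 times what its gamma flask loses, which differs from the factor of twice in my own reckoning from the floor.

The simulation gives 97.7 % for alpha, 95.2 % for zeta, 96.8 % for gamma and 97.7 % for delta, with best none. Zeta lies 2.5 points below alpha, which goes against a single share for all set-ups, but the first chemist keeps the flasks alpha, gamma and delta, which span 0.90 points, less than the margin of 2 points.

    reagent + catalyst intermediate B → catalyst intermediate C (k = 12.0 M⁻¹ min⁻¹)
    catalyst intermediate A ⇌ catalyst intermediate B (K = 59.0, k = 2.20 min⁻¹)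
    starting material + free catalyst → catalyst intermediate A (k = 5.40 M⁻¹ min⁻¹)
    target ⇌ isomer of the product (K = 0.820, k = 0.00180 min⁻¹)
    catalyst intermediate C → free catalyst + target (k = 18.0 min⁻¹)

The half-life of target by its forward step alone, 6.4 h, is much longer than the 30 min of the run. Age multiplied by ln(2) and divided by that half-life gives 2.71 % for gamma, which loses 3.20 %, and 5.42 % for zeta, which loses 4.80 %.

The runs are simulated for substances that don't exist.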